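Slowness is your instrument here: a slow flask gives whatever spoils target more minutes to act, so compare a slow flask with a fast one at equal catalyst work, and not at equal minutes.

| flask | substrate | free catalyst | time |
|---|---|---|---|
| larch | 0.120 M | 2.40 × 10⁻⁴ M |  |
| cedar | 0.0720 M | 2.40 × 10⁻⁴ M |  |
| birch | 0.180 M | 2.40 × 10⁻⁴ M |  |
| maple | 0.120 M | 7.20 × 10⁻⁴ M |  |
| elm | 0.0400 M | 2.40 × 10⁻⁴ M | 30 min |

| larch run: time / min | larch run: [target] / M | cedar run: time / min | cedar run: [target] / M | birch run: time / min | birch run: [target] / M | maple run: time / min | maple run: [target] / M |
|---|---|---|---|---|---|---|---|
| 5.0 | 0.0144 | 5.0 | 0.0072 | 5.0 | 0.0256 | 5.0 | 0.0341 |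
| 10 | 0.0250 | 10 | 0.0115 | 10 | 0.0439 | 10 | 0.0525 |
| 15 | 0.0317 | 15 | 0.0152 | 15 | 0.0585 | 15 | 0.0620 |
| 20 | 0.0385 | 20 | 0.0178 | 20 | 0.0684 | 20 | 0.0672 |
| 25 | 0.0430 | 25 | 0.0192 | 25 | 0.0754 | 25 | 0.0690 |
| 30 | 0.0465 | 30 | 0.0225 | 30 | 0.0804 | 30 | 0.0708 |

(readings scatter by 6 × 10⁻⁴ M)

- reaction order in [free catalyst] at the outset, round the charge of the larch run, defined at two percent of the substrate turned into target
- reaction order in [substrate] at the outset, round the charge of the larch run, defined at two percent of the substrate turned into target (one fixed amount of target, the same in the runs compared)
- target in the elm run at 30 min, as a share of the substrate charged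
- which of these the readings show (the product decays / nothing beyond the main steps / the substrate is lost by itself / the catalyst dies in pairs)

- Overall: substrate -> target, with free catalyst as catalyst.
- Constant volume, constant temperature.
- The analysis sees a species whether free or bound.
- An order is taken over about fifteen percent of the charge, up and down.

1. Define the dose D = C·t, with C the charge of free catalyst and t the time (the axis of variable time normalisation). The larch and maple runs share one substrate charge, and maple holds 3.00 times the catalyst of larch. If the rate follows the first power of catalyst and target is simply made, their curves coincide on D.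

2. First way: maple at 10 min reads 0.0525 M, and larch at the equal dose, 30 min, reads 0.0465 M. Larch, the slower run, lags by 0.00600 M, which is 7.07 standard deviations of such a difference. Catalyst dying in pairs leaves the share of catalyst still alive a function of D, so it keeps the two curves together on D, yet maple reads higher than larch at equal dose. Suppose instead that target decays in a first-order step. The lag is then that constant times the difference of the areas under the two curves. Call the lag divided by that difference of trapezoid areas the equal-dose decay constant k_d: 0.0104 min⁻¹.

3. Second way: the pair maple at 5.0 min and larch at 15 min, whose lag comes from other readings, gives 0.0126 min⁻¹, with a scatter of 0.00444 min⁻¹. The two ways differ by less than that, so I trust k_d.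

4. My reckoning: catalyst order about 1, from that near-coincidence on D. Target decay is my verdict, though substrate lost by itself also leaves the slower run behind, and these pairs cannot separate the two. The substrate order is above 1.38, the value from the first readings of birch and cedar, since birch has by then turned 14.2% of its charge, more than the 10.0% of cedar. Carrying the final shares of cedar and birch along ln of the charge puts the elm run at 22.6%.

5. The forecast gives 1, 1.45 and 21%, and names the catalyst dies in pairs, in its words “loss is second order in catalyst: it dies in pairs”.

The flask gives 1.0, 1.7, 21.5% and the product decays.

    free catalyst + substrate ⇌ catalyst-substrate complex, settled at all times (3.490 M⁻¹)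
    catalyst-substrate complex + substrate ⇌ doubly bound catalyst, settled at all times (1.250 M⁻¹)
    doubly bound catalyst → target + catalyst-substrate complex (309.6 min⁻¹)
    target → decomposed product (0.01110 min⁻¹)

In the maple run the doubly bound catalyst went on making target while target already present passed to decomposed product, at 7.86 × 10⁻⁴ M min⁻¹ on the reading at 30 min, against a read net gain of 3.60 × 10⁻⁴ M min⁻¹ over the last interval. In the elm run the same two steps ran together for 30 min: target stood at 21.5% of the substrate charged, and k_d, taken on a straight rise, puts the target already lost at 3.35% of that charge.

The earlier runs and the new flask come from a simulation from invented constants; noise was put on by code.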